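The route rests on cutting the C5–C6 bond of the 1,2-dioxane ring (O1, O2, C3–C6). The feature exploited is C6, the hydrogen-free ring carbon that carries O1, C5, a methyl group and C7. It is a masked methyl ketone and can react as a peroxycarbenium ion. The precursor is an acyclic methoxy peroxyketal in which a C1–C5 allylsilane hydroperoxide (C3 preset) and the citronellal-derived C6–C17 ketone are already joined through O1–O2. One Lewis acid operation then makes the hindered C5–C6 bond intramolecularly, closes the ring and sets C6 relative to C3. It also leaves a C4 methylene group from which the C4 methyl stereocentre is made.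

Key step: step 14

Numbering: C1 is the carboxyl carbon and C2 its CH2. The ring is O1–O2–C3–C4–C5–C6, with O2 on C3 and O1 on C6. The side chain is C7–C17, with the methyl branch on C8 and phenyl on C17.
Remark on the chemistry: centres that are erased or ionised later (the carbinol carbon made in step 2, the ketal carbon made in step 13) are carried as epimer mixtures, and the SMILES of the peroxyketal shows one epimer.

Step 1
Reactants: 1 (6-bromohexyl)benzene
Product: 2 (6-phenylhexyl)triphenylphosphonium bromide
Conditions: PPh3, MeCN, reflux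
Reagents that add atoms: triphenylphosphine, c1ccc(cc1)P(c1ccccc1)c1ccccc1
Why: SN2 quaternisation of an unhindered primary bromide by PPh3 is the standard entry to a Wittig salt.

Step 2
Reactants: 3 (R)-citronellal
Product: 4 (4R)-4,8-dimethylnon-7-en-2-ol (C2 epimers)
Conditions: MeMgBr, Et2O, 0 °C
Reagents that add atoms: methylmagnesium bromide, C[Mg]Br
Why: Grignard addition to the aldehyde brings in the future C6 methyl group; the new carbinol centre forms without control, which is harmless because step 6 erases it, and C8 is not touched.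

Step 3
Reactants: 4 (4R)-4,8-dimethylnon-7-en-2-ol
Product: 6 (4R)-6-hydroxy-4-methylheptanal (C6 epimers), via ozonide 5 (not isolated)
Conditions: O3, CH2Cl2, −78 °C; then Me2S, −78 °C to rt
Reagents that add atoms: ozone, [O-][O+]=O
Why: Ozonolysis with reductive work-up cleaves the only alkene to the C11 aldehyde, and the free secondary alcohol is inert to ozone at low temperature.

Step 4
Reactants: 6 (4R)-6-hydroxy-4-methylheptanal; 2 (6-phenylhexyl)triphenylphosphonium bromide
Product: 8 (4R,7Z)-4-methyl-13-phenyltridec-7-en-2-ol (C2 epimers), via ylide 7 (not isolated)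
Conditions: 2 (2.2 equiv), NaN(SiMe3)2 (2.1 equiv), THF, 0 °C; then 6, −78 °C to rt
Reagents that add atoms: none
Why: Wittig olefination with the non-stabilised ylide joins C11 to C12; the extra ylide covers the free hydroxyl group, and the alkene geometry (mainly Z) is irrelevant because it is hydrogenated next.

Step 5
Reactants: 8 (4R,7Z)-4-methyl-13-phenyltridec-7-en-2-ol
Product: 9 (4R)-4-methyl-13-phenyltridecan-2-ol (C2 epimers)
Conditions: H2 (1 atm), Pd/C (10 wt %), EtOAc, rt
Reagents that add atoms: none
Why: Heterogeneous catalytic hydrogenation saturates the disubstituted alkene, leaves the phenyl ring and the alcohol alone, and completes the nine-methylene C9–C17 chain.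

Step 6
Reactants: 9 (4R)-4-methyl-13-phenyltridecan-2-ol
Product: 10 (4R)-4-methyl-13-phenyltridecan-2-one
Conditions: Pr4N[RuO4] (5 mol %), NMO, 4 Å MS, CH2Cl2, rt
Reagents that add atoms: none
Why: Ley–Griffith oxidation turns the secondary alcohol into the C6 methyl ketone under neutral conditions; C8 is β to the carbonyl group and cannot epimerise.

Step 7
Reactants: 10 (4R)-4-methyl-13-phenyltridecan-2-one
Product: 11 [(10R)-12,12-dimethoxy-10-methyltridecyl]benzene
Conditions: HC(OMe)3, MeOH, p-TsOH·H2O (cat.), rt; Et3N quench, filtration through basic alumina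
Reagents that add atoms: trimethyl orthoformate, COC(OC)OC
Why: Acid-catalysed ketalisation, driven by the orthoester as water scavenger, gives the dimethyl ketal, which is the activated form of the ketone needed for exchange with a hydroperoxide.

Step 8
Reactants: 12 (2-bromoallyl)trimethylsilane; 13 3-[(tert-butyldimethylsilyl)oxy]propanal
Product: 15 rac-1-[(tert-butyldimethylsilyl)oxy]-4-[(trimethylsilyl)methyl]pent-4-en-3-ol, via vinyllithium 14 (not isolated)
Conditions: 12, t-BuLi (2.0 equiv), Et2O, −78 °C; then 13, −78 °C
Reagents that add atoms: none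
Why: Bromine–lithium exchange followed by 1,2-addition of the vinyllithium to the aldehyde forms C3–C4 and puts the allylsilane in place; C3 is racemic at this point and is corrected in steps 9 and 10.

Step 9
Reactants: 15 rac-1-[(tert-butyldimethylsilyl)oxy]-4-[(trimethylsilyl)methyl]pent-4-en-3-ol
Product: 16 1-[(tert-butyldimethylsilyl)oxy]-4-[(trimethylsilyl)methyl]pent-4-en-3-one
Conditions: Pr4N[RuO4] (5 mol %), NMO, 4 Å MS, CH2Cl2, 0 °C to rt
Reagents that add atoms: none
Why: Ley–Griffith oxidation of the allylic alcohol runs under neutral, anhydrous conditions, which protect the allylsilane from protodesilylation and the β-silyloxy ketone from elimination.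

Step 10
Reactants: 16 1-[(tert-butyldimethylsilyl)oxy]-4-[(trimethylsilyl)methyl]pent-4-en-3-one
Product: 17 (3R)-1-[(tert-butyldimethylsilyl)oxy]-4-[(trimethylsilyl)methyl]pent-4-en-3-ol
Conditions: (S)-Me-CBS oxazaborolidine (20 mol %), catecholborane, toluene, −78 °C
Reagents that add atoms: none
Why: Corey–Bakshi–Shibata reduction: the α-branched alkenyl group acts as the large substituent and the CH2CH2OTBS chain as the small one, so the (S)-catalyst should give the (R)-carbinol, and catecholborane at low temperature avoids hydroboration and conjugate reduction.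

Step 11
Reactants: 17 (3R)-1-[(tert-butyldimethylsilyl)oxy]-4-[(trimethylsilyl)methyl]pent-4-en-3-ol
Product: 18 (3R)-1-[(tert-butyldimethylsilyl)oxy]-4-[(trimethylsilyl)methyl]pent-4-en-3-yl methanesulfonate
Conditions: Ms2O, Et3N, CH2Cl2, −20 °C; cold work-up, used crude at once
Reagents that add atoms: methanesulfonic anhydride, CS(=O)(=O)OS(C)(=O)=O
Why: Sulfonylation takes place at oxygen with retention at C3, and the anhydride replaces the sulfonyl chloride so that no chloride ion is present to displace the reactive allylic mesylate.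

Step 12
Reactants: 18 (3R)-1-[(tert-butyldimethylsilyl)oxy]-4-[(trimethylsilyl)methyl]pent-4-en-3-yl methanesulfonate
Product: 19 (3S)-1-[(tert-butyldimethylsilyl)oxy]-4-[(trimethylsilyl)methyl]pent-4-en-3-yl hydroperoxide
Conditions: 30 % aq H2O2 (large excess), KOH, MeOH–THF, 0 °C
Reagents that add atoms: hydrogen peroxide, OO
Why: SN2 displacement of a secondary sulfonate by the hydroperoxide anion, a small α-effect nucleophile, inverts C3 from R to S; anionic oxygen nucleophiles attack such allylic sulfonates at the carbon bearing the leaving group, and the low temperature holds back ionisation.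

Step 13
Reactants: 19 (3S)-1-[(tert-butyldimethylsilyl)oxy]-4-[(trimethylsilyl)methyl]pent-4-en-3-yl hydroperoxide; 11 [(10R)-12,12-dimethoxy-10-methyltridecyl]benzene
Product: 20 (3S)-1-[(tert-butyldimethylsilyl)oxy]-4-[(trimethylsilyl)methyl]pent-4-en-3-yl (4R)-2-methoxy-4-methyl-13-phenyltridecan-2-yl peroxide (both ketal epimers)
Conditions: 11 (1.3 equiv), PPTS (10 mol %), 4 Å MS, CH2Cl2, rt
Reagents that add atoms: none
Why: Acid-catalysed transketalisation: the ketal loses methanol to a methoxycarbenium ion that the hydroperoxide captures through its terminal oxygen, the excess of 11 and the sieves stop the exchange at the mixed peroxyketal, and C3 and C8 are not involved.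

Step 14
Reactants: 20 mixed methoxy peroxyketal (both ketal epimers)
Product: 22 tert-butyl(dimethyl){2-[(3S,6R)-6-methyl-4-methylidene-6-[(2R)-2-methyl-11-phenylundecyl]-1,2-dioxan-3-yl]ethoxy}silane, via peroxycarbenium ion 21 (not isolated)
Conditions: SnCl4 (1.1 equiv), 2,6-di-tert-butyl-4-methylpyridine (0.2 equiv), CH2Cl2 (0.02 M), −78 °C; aq NaHCO3 quench
Reagents that add atoms: none
Why: SnCl4 binds the more basic methoxy oxygen and expels it, so both ketal epimers converge on the planar ion 21 (C6=O1+–O2); the terminal alkene carbon C5 then attacks C6, charge builds up at C4 under assistance of the C–Si bond, and chloride removes silicon to leave the C4 exocyclic methylene. This is the peroxide counterpart of the silyl-Prins (intramolecular Hosomi–Sakurai) cyclisation, a known reaction of monoperoxyketals that carry an allylsilane. The 1,2-dioxane ring closes in a 6-endo-trig mode with respect to the C6=O1 bond, the alkene also reacting in the endo sense, through a chair-like transition state. C6, the only new stereocentre, is controlled by the preset C3 centre: the β-branched C7 arm should lie anti to O2 on the cation and hence pseudoequatorial, while the C3 silyloxyethyl arm should turn pseudoaxial to escape eclipsing with the CH2SiMe3 group on C4, which places C2 and C7 on the same ring face (6R). Chemoselectivity (loss of methoxide, not of the peroxide) rests on the lower basicity of peroxide oxygen, and regioselectivity rests on the β-silicon effect, which directs attack through C5 and keeps positive charge from resting unassisted next to O–O. The facial bias at C6 is only moderate, so the C6 epimer is the expected by-product and is to be removed by chromatography at this stage.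

Step 15
Reactants: 22 4-methylidene-1,2-dioxane TBS ether
Product: 23 tert-butyl(dimethyl){2-[(3S,4S,6R)-4,6-dimethyl-6-[(2R)-2-methyl-11-phenylundecyl]-1,2-dioxan-3-yl]ethoxy}silane
Conditions: KO2CN=NCO2K (large excess), AcOH, MeOH–CH2Cl2, 0 °C to rt
Reagents that add atoms: none
Why: Diimide reduction is a concerted syn transfer of two hydrogens that spares O–O bonds; the alkene face carrying the C2 and C7 arms is blocked in both chair forms (axial C3 arm beside the alkene in one, axial C7 arm in a 1,3-relation in the other), so hydrogen should arrive from the face of the small C6 methyl group and push the new C4 methyl cis to C2 and C7 (4S).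

Step 16
Reactants: 23 4,6-dimethyl-1,2-dioxane TBS ether
Product: 24 2-[(3S,4S,6R)-4,6-dimethyl-6-[(2R)-2-methyl-11-phenylundecyl]-1,2-dioxan-3-yl]ethanol
Conditions: HF·pyridine, pyridine–THF, 0 °C to rt
Reagents that add atoms: none
Why: Fluoride-mediated desilylation in an acidic buffer removes the TBS group without the basic conditions that could trigger Kornblum–DeLaMare cleavage at C3–H.

Step 17
Reactants: 24 2-[(3S,4S,6R)-4,6-dimethyl-6-[(2R)-2-methyl-11-phenylundecyl]-1,2-dioxan-3-yl]ethanol
Product: 26 2-[(3S,4S,6R)-4,6-dimethyl-6-[(2R)-2-methyl-11-phenylundecyl]-1,2-dioxan-3-yl]acetic acid (target), via aldehyde 25 (not isolated)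
Conditions: TEMPO (20 mol %), PhI(OAc)2 (2.5 equiv), MeCN–H2O (1:1), rt
Reagents that add atoms: water, O
Why: Oxoammonium (TEMPO) oxidation takes the primary alcohol through aldehyde 25 and its hydrate to the acid in a weakly acidic medium, so the β-peroxy aldehyde never meets base, and the O–O bond, the phenyl ring and all four stereocentres stay untouched.

Compound list
1 | (6-bromohexyl)benzene | BrCCCCCCc1ccccc1 | starting material
2 | (6-phenylhexyl)triphenylphosphonium bromide | [Br-].c1ccc(CCCCCC[P+](c2ccccc2)(c2ccccc2)c2ccccc2)cc1 | intermediate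
3 | (R)-citronellal | C[C@H](CCC=C(C)C)CC=O | starting material
4 | (4R)-4,8-dimethylnon-7-en-2-ol (C2 epimers) | C[C@H](CCC=C(C)C)CC(C)O | intermediate
5 | 5-[(3R)-5-hydroxy-3-methylhexyl]-3,3-dimethyl-1,2,4-trioxolane (ozonide, not isolated) | C[C@H](CCC1OOC(C)(C)O1)CC(C)O | intermediate
6 | (4R)-6-hydroxy-4-methylheptanal (C6 epimers) | C[C@H](CCC=O)CC(C)O | intermediate
7 | (6-phenylhexylidene)triphenylphosphorane (not isolated) | C(CCCCCc1ccccc1)=P(c1ccccc1)(c1ccccc1)c1ccccc1 | intermediate
8 | (4R,7Z)-4-methyl-13-phenyltridec-7-en-2-ol (C2 epimers) | C[C@H](CC/C=C\CCCCCc1ccccc1)CC(C)O | intermediate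
9 | (4R)-4-methyl-13-phenyltridecan-2-ol (C2 epimers) | C[C@H](CCCCCCCCCc1ccccc1)CC(C)O | intermediate
10 | (4R)-4-methyl-13-phenyltridecan-2-one | C[C@H](CCCCCCCCCc1ccccc1)CC(C)=O | intermediate
11 | [(10R)-12,12-dimethoxy-10-methyltridecyl]benzene | C[C@H](CCCCCCCCCc1ccccc1)CC(C)(OC)OC | intermediate
12 | (2-bromoallyl)trimethylsilane | C=C(Br)C[Si](C)(C)C | starting material
13 | 3-[(tert-butyldimethylsilyl)oxy]propanal | O=CCCO[Si](C)(C)C(C)(C)C | starting material
14 | [3-(trimethylsilyl)prop-1-en-2-yl]lithium (not isolated) | [Li]C(=C)C[Si](C)(C)C | intermediate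
15 | rac-1-[(tert-butyldimethylsilyl)oxy]-4-[(trimethylsilyl)methyl]pent-4-en-3-ol | C[Si](C)(C)CC(=C)C(O)CCO[Si](C)(C)C(C)(C)C | intermediate
16 | 1-[(tert-butyldimethylsilyl)oxy]-4-[(trimethylsilyl)methyl]pent-4-en-3-one | C[Si](C)(C)CC(=C)C(=O)CCO[Si](C)(C)C(C)(C)C | intermediate
17 | (3R)-1-[(tert-butyldimethylsilyl)oxy]-4-[(trimethylsilyl)methyl]pent-4-en-3-ol | C[Si](C)(C)CC(=C)[C@@H](CCO[Si](C)(C)C(C)(C)C)O | intermediate
18 | (3R)-1-[(tert-butyldimethylsilyl)oxy]-4-[(trimethylsilyl)methyl]pent-4-en-3-yl methanesulfonate | C[Si](C)(C)CC(=C)[C@@H](CCO[Si](C)(C)C(C)(C)C)OS(C)(=O)=O | intermediate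
19 | (3S)-1-[(tert-butyldimethylsilyl)oxy]-4-[(trimethylsilyl)methyl]pent-4-en-3-yl hydroperoxide | C[Si](C)(C)CC(=C)[C@H](CCO[Si](C)(C)C(C)(C)C)OO | intermediate
20 | mixed methoxy peroxyketal of 19 and ketone 10 (formed and used as both ketal epimers, one drawn) | C[Si](C)(C)CC(=C)[C@H](CCO[Si](C)(C)C(C)(C)C)OO[C@](C)(OC)C[C@H](C)CCCCCCCCCc1ccccc1 | intermediate
21 | C6 peroxycarbenium ion (not isolated) | C[Si](C)(C)CC(=C)[C@H](CCO[Si](C)(C)C(C)(C)C)O[O+]=C(C)C[C@H](C)CCCCCCCCCc1ccccc1 | intermediate
22 | tert-butyl(dimethyl){2-[(3S,6R)-6-methyl-4-methylidene-6-[(2R)-2-methyl-11-phenylundecyl]-1,2-dioxan-3-yl]ethoxy}silane | C[C@H](CCCCCCCCCc1ccccc1)C[C@]1(C)CC(=C)[C@H](CCO[Si](C)(C)C(C)(C)C)OO1 | intermediate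
23 | tert-butyl(dimethyl){2-[(3S,4S,6R)-4,6-dimethyl-6-[(2R)-2-methyl-11-phenylundecyl]-1,2-dioxan-3-yl]ethoxy}silane | C[C@H](CCCCCCCCCc1ccccc1)C[C@]1(C)C[C@H](C)[C@H](CCO[Si](C)(C)C(C)(C)C)OO1 | intermediate
24 | 2-[(3S,4S,6R)-4,6-dimethyl-6-[(2R)-2-methyl-11-phenylundecyl]-1,2-dioxan-3-yl]ethanol | C[C@H](CCCCCCCCCc1ccccc1)C[C@]1(C)C[C@H](C)[C@H](CCO)OO1 | intermediate
25 | 2-[(3S,4S,6R)-4,6-dimethyl-6-[(2R)-2-methyl-11-phenylundecyl]-1,2-dioxan-3-yl]acetaldehyde (not isolated) | C[C@H](CCCCCCCCCc1ccccc1)C[C@]1(C)C[C@H](C)[C@H](CC=O)OO1 | intermediate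
26 | 2-[(3S,4S,6R)-4,6-dimethyl-6-[(2R)-2-methyl-11-phenylundecyl]-1,2-dioxan-3-yl]acetic acid | C[C@H](CCCCCCCCCc1ccccc1)C[C@]1(C)C[C@H](C)[C@H](CC(=O)O)OO1 | target

Total step count: 17.
Longest linear sequence: 11 steps from (R)-citronellal 3 (steps 2–7 and 13–17).

Steps most likely to fail

Step 14 (key step).
- **What may go wrong:** ionisation at the peroxide oxygen or heterolysis of the O–O bond in place of methoxide loss, protodesilylation of the allylsilane by adventitious acid, and poor facial selectivity at C6.
- **Fallback (sets out from 19 and 10, comes back at 22):** the cation is reached by condensation and not from a preformed methoxy ketal. Hydroperoxide 19 is silylated (Me3SiCl, Et3N, CH2Cl2, 0 °C) to the trimethylsilyl peroxide F1. This peroxide and ketone 10 are then treated with catalytic Me3SiOTf in CH2Cl2 at −78 °C, as in a silyl-modified Sakurai reaction. Silyl transfer should give the trimethylsilyloxy peroxyketal F2, which loses its silyloxy group irreversibly as the disiloxane. Ion 21 then arises without chloride and without a stoichiometric Lewis acid, paired with a different counter-ion, and closes to 22. Steps 7 and 13 fall away.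

Step 12.
- **What may go wrong:** ionisation of the allylic sulfonate in the protic medium with erosion of configuration at C3, allylic transposition, elimination towards the diene, and double alkylation of hydrogen peroxide.
- **Fallback (sets out from 10 and 18, comes back at 20):** the peroxide nucleophile is carried by the ketone half, so that the free hydroperoxide 19 and step 13 are bypassed. Wittig methylenation of 10 (Ph3P=CH2, THF, 0 °C) gives the 1,1-disubstituted alkene F3. Ozonolysis of it in MeOH–CH2Cl2 at −78 °C should give the α-methoxy hydroperoxide F4, by methanol capture of the more substituted Criegee carbonyl oxide. Its caesium salt (CsOH·H2O, DMF, 0 °C) is alkylated by mesylate 18 with inversion to give 20 directly. The aprotic medium disfavours ionisation, and a nucleophile with a single O–H cannot be alkylated twice.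

Step 15.
- **What may go wrong:** poor facial selectivity of hydrogen delivery to the exocyclic alkene, and sluggish reduction of a 1,1-disubstituted alkene by diimide.
- **Fallback (sets out from 22, comes back at 23):** hydrogen is brought to C4 by a much bulkier reagent, and the resulting carbon–boron bond is then taken down to methyl. Hydroboration with 9-BBN (THF, 0 °C to rt) should place boron on the exocyclic CH2 and hydrogen on C4 from the open face, giving the B-alkyl borane F5. Oxidation with NaBO3·4H2O gives the hydroxymethyl dioxane F6. Appel-type iodination (preformed Ph3P·I2, imidazole, CH2Cl2, 0 °C) gives the iodomethyl dioxane F7. NaBH4 in DMSO at rt, an ionic reduction that avoids carbon radicals near the O–O bond, then gives 23.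

Further compounds
F1 | step 14 | (3S)-1-[(tert-butyldimethylsilyl)oxy]-4-[(trimethylsilyl)methyl]pent-4-en-3-yl trimethylsilyl peroxide | C[Si](C)(C)CC(=C)[C@H](CCO[Si](C)(C)C(C)(C)C)OO[Si](C)(C)C
F2 | step 14 | trimethylsilyloxy peroxyketal of 19 and 10 (ketal epimers) | C[Si](C)(C)CC(=C)[C@H](CCO[Si](C)(C)C(C)(C)C)OOC(C)(O[Si](C)(C)C)C[C@H](C)CCCCCCCCCc1ccccc1
F3 | step 12 | [(10R)-10,12-dimethyltridec-12-en-1-yl]benzene | C[C@H](CCCCCCCCCc1ccccc1)CC(C)=C
F4 | step 12 | (4R)-2-methoxy-4-methyl-13-phenyltridecan-2-yl hydroperoxide (C2 epimers) | C[C@H](CCCCCCCCCc1ccccc1)CC(C)(OC)OO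
F5 | step 15 | 9-{[(3S,4S,6R)-3-(2-TBSO-ethyl)-6-methyl-6-[(2R)-2-methyl-11-phenylundecyl]-1,2-dioxan-4-yl]methyl}-9-borabicyclo[3.3.1]nonane | C[C@H](CCCCCCCCCc1ccccc1)C[C@]1(C)C[C@H](CB2C3CCCC2CCC3)[C@H](CCO[Si](C)(C)C(C)(C)C)OO1
F6 | step 15 | [(3S,4R,6R)-3-(2-TBSO-ethyl)-6-methyl-6-[(2R)-2-methyl-11-phenylundecyl]-1,2-dioxan-4-yl]methanol | C[C@H](CCCCCCCCCc1ccccc1)C[C@]1(C)C[C@H](CO)[C@H](CCO[Si](C)(C)C(C)(C)C)OO1
F7 | step 15 | 4-(iodomethyl) analogue of 23, CH2I cis to the C2 and C7 arms | C[C@H](CCCCCCCCCc1ccccc1)C[C@]1(C)C[C@H](CI)[C@H](CCO[Si](C)(C)C(C)(C)C)OO1
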